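**Plan**

- Retrosynthesis: the C40 chain is cut at C11=C12 and C11'=C12' (two Wittig olefinations), giving (2E,4E,6E)-2,7-dimethylocta-2,4,6-trienedial and two C15 phosphonium salts. The acetylenic salt is cut further at C8–C9 (Sonogashira) and C7≡C8 (one-carbon homologation), the olefinic salt at C7'=C8' (Horner–Wadsworth–Emmons), so both halves come from one C10 ring aldehyde.
- Enabling feature: that aldehyde maps onto safranal, whose ring already holds C1–C6, C7 and the three methyl groups, with the C5=C6 alkene in place and the cis C3=C4 alkene, conjugated to C5=C6, lying exactly where each end ring carries its trans-3,4-diol.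
- Rings: no carbocycle is built; the only ring formed is an oxirane across C3–C4, which water then opens at allylic C4.
- Forward order: safranal to ring aldehyde 9; 9 to the olefinic C15 salt and on to a C25 aldehyde with the C10 dialdehyde; 9 to the ring alkyne and the acetylenic C15 salt; final C11=C12 bond; global desilylation.
- Stereochemistry: one Mn(salen)-catalysed epoxidation sets C3 (S) and C4 (R); anti hydrolysis inverts C4 to give the (3S,4S)-diol, which serves both end groups. Alkene geometry comes from E-selective phosphonate olefination, an (E)-enol triflate, and thermal equilibration of the hindered cis Wittig products.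

Key step: step 3

Remark: carotenoid numbering is used for the end group (C1 gem-dimethyl carbon, C5 methyl-bearing ring carbon, C6 ring carbon carrying C7; primes for the olefinic half). The (R,R)-catalyst is assigned to the (3S,4R)-oxirane by analogy with indene and 1,2-dihydronaphthalene; the sense is to be confirmed on diol 6, and the (S,S)-complex substituted if it proves opposite. TBS = tert-butyldimethylsilyl.

**Route**

Step 1
Reactants: 1 safranal
Product: 2 safranol
Conditions: NaBH4, CeCl3·7H2O, MeOH, 0 °C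
Reagents that add atoms: none
Why: Luche reduction delivers hydride 1,2 to the hindered dienal carbonyl, the cerium salt suppressing conjugate addition so that both ring alkenes stay in place.

Step 2
Reactants: 2 safranol; 3 pivaloyl chloride
Product: 4 safranyl pivalate
Conditions: pyridine, DMAP (cat.), CH2Cl2, 0 °C to rt
Reagents that add atoms: none
Why: DMAP-catalysed acylation of the primary allylic alcohol gives an ester that should tolerate bleach at pH 11 and dilute acid and can later be removed reductively.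

Step 3
Reactants: 4 safranyl pivalate
Product: 5 (3S,4R)-3,4-epoxide of safranyl pivalate
Conditions: (R,R)-(salen)MnCl (5 mol %; salen = N,N'-bis(3,5-di-tert-butylsalicylidene)cyclohexane-1,2-diaminate), 4-phenylpyridine N-oxide (20 mol %), aq. NaOCl buffered to pH 11.3 with Na2HPO4, CH2Cl2, 0 °C
Reagents that add atoms: sodium hypochlorite, [Na+].[O-]Cl
Why: Jacobsen–Katsuki epoxidation: hypochlorite oxidises the trivalent manganese complex to an oxomanganese species with pentavalent manganese, which the cis C3=C4 alkene approaches side-on; the first C–O bond forms at C3, leaving a radical at C4 stabilised by allylic delocalisation into C5=C6, and its collapse onto oxygen forms the second C–O bond. The oxirane thus closes by oxygen-atom transfer, a formal [2+1] addition ending in three-membered ring closure at C4, and the six-membered ring enforces cis fusion. Both new stereocentres, C3 (S) and C4 (R), are fixed by the enantioface that the (R,R)-diaminocyclohexane backbone and the tert-butyl groups of the ligand leave open, the sense following that known for indene and 1,2-dihydronaphthalene with the C5=C6 alkenyl group in the role of the arene. Site selectivity between the two alkenes is needed and is secured by the substrate: C3=C4 is cis-disubstituted, conjugated and unhindered, the best substrate class for this catalyst, whereas C5=C6 is tetrasubstituted and screened by the C1 gem-dimethyl group and the CH2OPiv arm. The buffered basic medium should keep the acid-labile vinyl oxirane intact, and the quaternary C1 rules out aromatisation.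

Step 4
Reactants: 5 (3S,4R)-3,4-epoxide of safranyl pivalate
Product: 6 (3S,4S)-trans-3,4-diol pivalate
Conditions: HClO4 (cat.), THF/H2O 3:1, 0 °C
Reagents that add atoms: water, O
Why: Acid-catalysed hydrolysis of a vinyl epoxide opens the protonated oxirane at allylic C4, where charge is delocalised into C5=C6, with water entering anti to the leaving oxygen, so C4 inverts (R to S) while C3 stays S, and attack at C6 is blocked by quaternary C1 and the CH2OPiv group.

Step 5
Reactants: 6 (3S,4S)-trans-3,4-diol pivalate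
Product: 7 (3S,4S)-3,4-bis(TBS) ether pivalate
Conditions: TBSOTf, 2,6-lutidine, CH2Cl2, −78 to 0 °C
Reagents that add atoms: tert-butyldimethylsilyl triflate, CC(C)(C)[Si](C)(C)OS(=O)(=O)C(F)(F)F
Why: Silylation with the silyl triflate and a hindered base is forcing enough for both secondary hydroxyls, including the allylic C4–OH next to the C5 methyl, and leaves no free alcohol to interfere with the later oxidation.

Step 6
Reactants: 7 (3S,4S)-3,4-bis(TBS) ether pivalate
Product: 8 (3S,4S)-3,4-bis(TBS-oxy) ring carbinol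
Conditions: i-Bu2AlH, CH2Cl2, −78 °C; aq. potassium sodium tartrate work-up
Reagents that add atoms: none
Why: Reductive ester cleavage with the aluminium hydride removes the hindered pivalate, which resists mild methanolysis, without touching the silyl ethers.

Step 7
Reactants: 8 (3S,4S)-3,4-bis(TBS-oxy) ring carbinol
Product: 9 (3S,4S)-3,4-bis(TBS-oxy) ring aldehyde
Conditions: MnO2, CH2Cl2, rt
Reagents that add atoms: none
Why: Allylic oxidation with MnO2 stops at the enal, and the only free hydroxyl is the primary allylic one.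

Step 8
Reactants: 9 (3S,4S)-3,4-bis(TBS-oxy) ring aldehyde; 10 ethyl (2E)-4-(diethoxyphosphoryl)-3-methylbut-2-enoate
Product: 11 olefinic C15 ester (7E,9E)
Conditions: n-BuLi, DMPU, THF, −78 to 0 °C
Reagents that add atoms: none
Why: Horner–Wadsworth–Emmons olefination with the vinylogous phosphonate anion forms C7=C8 with E geometry and should give mainly the 9E ester, the minor 9Z isomer being removed by chromatography.

Step 9
Reactants: 11 olefinic C15 ester
Product: 12 olefinic C15 alcohol
Conditions: i-Bu2AlH, CH2Cl2, −78 °C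
Reagents that add atoms: none
Why: 1,2-Reduction of the conjugated ester by the aluminium hydride gives the allylic alcohol without affecting the diene or the silyl ethers.

Step 10
Reactants: 12 olefinic C15 alcohol
Product: 14 olefinic C15 triphenylphosphonium bromide, via olefinic C15 allylic bromide 13 (not isolated)
Conditions: CBr4, PPh3, CH2Cl2, 0 °C; then PPh3, rt
Reagents that add atoms: carbon tetrabromide, BrC(Br)(Br)Br; triphenylphosphine, c1ccc(cc1)P(c1ccccc1)c1ccccc1
Why: Appel bromination under neutral conditions, chosen over acidic PPh3·HBr so that the allylic C4 silyl ether is not ionised, is followed by SN2 quaternisation of the labile primary allylic bromide with triphenylphosphine.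

Step 11
Reactants: 14 olefinic C15 triphenylphosphonium bromide; 15 (2E,4E,6E)-2,7-dimethylocta-2,4,6-trienedial
Product: 17 all-E C25 aldehyde, via 11'Z C25 aldehyde 16 (not isolated)
Conditions: NaOMe, MeOH/CH2Cl2, rt, 15 in excess (3 equiv); then heptane, reflux
Reagents that add atoms: none
Why: Wittig olefination of the semi-stabilised allylic ylide with an excess of the symmetrical dialdehyde favours mono-condensation at C11'=C12', and the sterically strained 11'Z isomer formed alongside should revert thermally to the E isomer.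

Step 12
Reactants: 9 (3S,4S)-3,4-bis(TBS-oxy) ring aldehyde
Product: 18 (3S,4S)-3,4-bis(TBS-oxy) ring alkyne
Conditions: Me3SiCHN2, LiN(i-Pr)2, THF, −78 °C to rt
Reagents that add atoms: trimethylsilyldiazomethane, C[Si](C)(C)C=[N+]=[N-]
Why: Colvin rearrangement: lithiated trimethylsilyldiazomethane adds to the aldehyde, Peterson-type elimination and loss of dinitrogen give an alkylidene carbene, and a 1,2-hydrogen shift delivers the terminal alkyne, the aprotic medium avoiding the conjugate addition that enals suffer under methanolic homologation conditions.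

Step 13
Reactants: 19 ethyl acetoacetate
Product: 20 ethyl (2E)-3-(trifluoromethanesulfonyloxy)but-2-enoate
Conditions: Tf2O, aq. Me4NOH, hexanes, 5 to 10 °C
Reagents that add atoms: triflic anhydride, O=S(=O)(OS(=O)(=O)C(F)(F)F)C(F)(F)F
Why: O-Triflation of the enolate under a non-coordinating tetramethylammonium counter-ion proceeds through the extended enolate and should give the (E)-enol triflate, with the triflate trans to the ester.

Step 14
Reactants: 18 (3S,4S)-3,4-bis(TBS-oxy) ring alkyne; 20 ethyl (2E)-3-(trifluoromethanesulfonyloxy)but-2-enoate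
Product: 21 acetylenic C15 ester (9E)
Conditions: PdCl2(PPh3)2 (cat.), CuI (cat.), Et3N, THF, rt
Reagents that add atoms: none
Why: Sonogashira coupling: zerovalent palladium formed in situ inserts into the vinyl C–OTf bond and couples with the copper acetylide with retention of alkene geometry, so the E triflate becomes the 9E enyne.

Step 15
Reactants: 21 acetylenic C15 ester
Product: 22 acetylenic C15 alcohol
Conditions: i-Bu2AlH, CH2Cl2, −78 °C
Reagents that add atoms: none
Why: 1,2-Reduction of the conjugated ester by the aluminium hydride gives the allylic alcohol and leaves the enyne and silyl ethers untouched.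

Step 16
Reactants: 22 acetylenic C15 alcohol
Product: 24 acetylenic C15 triphenylphosphonium bromide, via acetylenic C15 allylic bromide 23 (not isolated)
Conditions: CBr4, PPh3, CH2Cl2, 0 °C; then PPh3, rt
Reagents that add atoms: carbon tetrabromide, BrC(Br)(Br)Br; triphenylphosphine, c1ccc(cc1)P(c1ccccc1)c1ccccc1
Why: Appel bromination followed by SN2 quaternisation, as in step 10, converts the allylic alcohol to the Wittig salt under neutral conditions that spare the C4 silyl ether.

Step 17
Reactants: 17 all-E C25 aldehyde; 24 acetylenic C15 triphenylphosphonium bromide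
Product: 26 all-E tetrakis-TBS C40 ether, via 11Z tetrakis-TBS C40 ether 25 (not isolated)
Conditions: NaOMe, MeOH/CH2Cl2, rt; then heptane, reflux (no iodine)
Reagents that add atoms: none
Why: Wittig olefination closes the chain at C11=C12, and thermal equilibration should convert the hindered 11Z isomer to E while, unlike iodine catalysis, leaving the unhindered 9E enyne bond alone.

Step 18
Reactants: 26 all-E tetrakis-TBS C40 ether
Product: 27 (3S,4S,3'S,4'S)-7,8-didehydro-β,β-carotene-3,4,3',4'-tetrol
Conditions: Bu4NF, AcOH, THF, rt to 40 °C, dark, argon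
Reagents that add atoms: none
Why: Fluoride-induced desilylation cleaves all four Si–O bonds without breaking a C–O bond, so the four stereocentres are untouched, and the acetic acid buffer spares the polyene from basic alkoxide.

**Compound list**

1 | safranal (2,6,6-trimethylcyclohexa-1,3-diene-1-carbaldehyde) | CC1=C(C=O)C(C)(C)CC=C1 | starting material
2 | safranol, (2,6,6-trimethylcyclohexa-1,3-dien-1-yl)methanol | CC1=C(CO)C(C)(C)CC=C1 | intermediate
3 | pivaloyl chloride | CC(C)(C)C(Cl)=O | starting material
4 | safranyl pivalate, (2,6,6-trimethylcyclohexa-1,3-dien-1-yl)methyl 2,2-dimethylpropanoate | CC1=C(COC(=O)C(C)(C)C)C(C)(C)CC=C1 | intermediate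
5 | (3S,4R)-3,4-epoxide of safranyl pivalate (carotenoid numbering), [(1R,6S)-2,4,4-trimethyl-7-oxabicyclo[4.1.0]hept-2-en-3-yl]methyl 2,2-dimethylpropanoate | CC1=C(COC(=O)C(C)(C)C)C(C)(C)C[C@@H]2O[C@H]12 | intermediate
6 | [(3S,4S)-3,4-dihydroxy-2,6,6-trimethylcyclohex-1-en-1-yl]methyl 2,2-dimethylpropanoate (trans-diol) | CC1=C(COC(=O)C(C)(C)C)C(C)(C)C[C@H](O)[C@H]1O | intermediate
7 | [(3S,4S)-3,4-bis(TBS-oxy)-2,6,6-trimethylcyclohex-1-en-1-yl]methyl 2,2-dimethylpropanoate | CC1=C(COC(=O)C(C)(C)C)C(C)(C)C[C@H](O[Si](C)(C)C(C)(C)C)[C@H]1O[Si](C)(C)C(C)(C)C | intermediate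
8 | [(3S,4S)-3,4-bis(TBS-oxy)-2,6,6-trimethylcyclohex-1-en-1-yl]methanol | CC1=C(CO)C(C)(C)C[C@H](O[Si](C)(C)C(C)(C)C)[C@H]1O[Si](C)(C)C(C)(C)C | intermediate
9 | (3S,4S)-3,4-bis(TBS-oxy)-2,6,6-trimethylcyclohex-1-ene-1-carbaldehyde | CC1=C(C=O)C(C)(C)C[C@H](O[Si](C)(C)C(C)(C)C)[C@H]1O[Si](C)(C)C(C)(C)C | intermediate
10 | ethyl (2E)-4-(diethoxyphosphoryl)-3-methylbut-2-enoate | CCOC(=O)/C=C(C)/CP(=O)(OCC)OCC | starting material
11 | ethyl (2E,4E)-5-[(3S,4S)-3,4-bis(TBS-oxy)-2,6,6-trimethylcyclohex-1-en-1-yl]-3-methylpenta-2,4-dienoate | CCOC(=O)/C=C(C)/C=C/C1=C(C)[C@H](O[Si](C)(C)C(C)(C)C)[C@@H](O[Si](C)(C)C(C)(C)C)CC1(C)C | intermediate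
12 | (2E,4E)-5-[(3S,4S)-3,4-bis(TBS-oxy)-2,6,6-trimethylcyclohex-1-en-1-yl]-3-methylpenta-2,4-dien-1-ol | OC/C=C(C)/C=C/C1=C(C)[C@H](O[Si](C)(C)C(C)(C)C)[C@@H](O[Si](C)(C)C(C)(C)C)CC1(C)C | intermediate
13 | (2E,4E)-1-bromo-5-[(3S,4S)-3,4-bis(TBS-oxy)-2,6,6-trimethylcyclohex-1-en-1-yl]-3-methylpenta-2,4-diene (formed in the flask, not isolated) | BrC/C=C(C)/C=C/C1=C(C)[C@H](O[Si](C)(C)C(C)(C)C)[C@@H](O[Si](C)(C)C(C)(C)C)CC1(C)C | intermediate
14 | {(2E,4E)-5-[(3S,4S)-3,4-bis(TBS-oxy)-2,6,6-trimethylcyclohex-1-en-1-yl]-3-methylpenta-2,4-dien-1-yl}triphenylphosphonium bromide | [Br-].c2ccccc2[P+](c3ccccc3)(c4ccccc4)C/C=C(C)/C=C/C1=C(C)[C@H](O[Si](C)(C)C(C)(C)C)[C@@H](O[Si](C)(C)C(C)(C)C)CC1(C)C | intermediate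
15 | (2E,4E,6E)-2,7-dimethylocta-2,4,6-trienedial (C10 dialdehyde) | O=C/C(C)=C/C=C/C=C(C)/C=O | starting material
16 | (2E,4E,6E,8Z,10E,12E)-isomer of 17, the 11'Z C25 aldehyde (formed in the flask, not isolated) | O=C/C(C)=C/C=C/C=C(C)/C=C\C=C(C)\C=C\C1=C(C)[C@H](O[Si](C)(C)C(C)(C)C)[C@@H](O[Si](C)(C)C(C)(C)C)CC1(C)C | intermediate
17 | (2E,4E,6E,8E,10E,12E)-13-[(3S,4S)-3,4-bis(TBS-oxy)-2,6,6-trimethylcyclohex-1-en-1-yl]-2,7,11-trimethyltrideca-2,4,6,8,10,12-hexaenal (all-E C25 aldehyde) | O=C/C(C)=C/C=C/C=C(C)/C=C/C=C(C)/C=C/C1=C(C)[C@H](O[Si](C)(C)C(C)(C)C)[C@@H](O[Si](C)(C)C(C)(C)C)CC1(C)C | intermediate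
18 | (3S,4S)-1-ethynyl-3,4-bis(TBS-oxy)-2,6,6-trimethylcyclohex-1-ene | CC1=C(C#C)C(C)(C)C[C@H](O[Si](C)(C)C(C)(C)C)[C@H]1O[Si](C)(C)C(C)(C)C | intermediate
19 | ethyl acetoacetate | CCOC(=O)CC(C)=O | starting material
20 | ethyl (2E)-3-(trifluoromethanesulfonyloxy)but-2-enoate | CCOC(=O)/C=C(C)/OS(=O)(=O)C(F)(F)F | intermediate
21 | ethyl (2E)-5-[(3S,4S)-3,4-bis(TBS-oxy)-2,6,6-trimethylcyclohex-1-en-1-yl]-3-methylpent-2-en-4-ynoate | CC1=C(C#C/C(C)=C/C(=O)OCC)C(C)(C)C[C@H](O[Si](C)(C)C(C)(C)C)[C@H]1O[Si](C)(C)C(C)(C)C | intermediate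
22 | (2E)-5-[(3S,4S)-3,4-bis(TBS-oxy)-2,6,6-trimethylcyclohex-1-en-1-yl]-3-methylpent-2-en-4-yn-1-ol | CC1=C(C#C/C(C)=C/CO)C(C)(C)C[C@H](O[Si](C)(C)C(C)(C)C)[C@H]1O[Si](C)(C)C(C)(C)C | intermediate
23 | (2E)-1-bromo-5-[(3S,4S)-3,4-bis(TBS-oxy)-2,6,6-trimethylcyclohex-1-en-1-yl]-3-methylpent-2-en-4-yne (formed in the flask, not isolated) | CC1=C(C#C/C(C)=C/CBr)C(C)(C)C[C@H](O[Si](C)(C)C(C)(C)C)[C@H]1O[Si](C)(C)C(C)(C)C | intermediate
24 | {(2E)-5-[(3S,4S)-3,4-bis(TBS-oxy)-2,6,6-trimethylcyclohex-1-en-1-yl]-3-methylpent-2-en-4-yn-1-yl}triphenylphosphonium bromide | [Br-].CC1=C(C#C/C(C)=C/C[P+](c2ccccc2)(c3ccccc3)c4ccccc4)C(C)(C)C[C@H](O[Si](C)(C)C(C)(C)C)[C@H]1O[Si](C)(C)C(C)(C)C | intermediate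
25 | (11Z)-isomer of 26 (formed in the flask, not isolated) | CC1=C(C#C\C(C)=C\C=C/C(C)=C/C=C/C=C(C)/C=C/C=C(C)/C=C/C2=C(C)[C@H](O[Si](C)(C)C(C)(C)C)[C@@H](O[Si](C)(C)C(C)(C)C)CC2(C)C)C(C)(C)C[C@H](O[Si](C)(C)C(C)(C)C)[C@H]1O[Si](C)(C)C(C)(C)C | intermediate
26 | all-E (3S,4S,3'S,4'S)-3,4,3',4'-tetrakis(TBS-oxy)-7,8-didehydro-β,β-carotene | CC1=C(C#C/C(C)=C/C=C/C(C)=C/C=C/C=C(C)/C=C/C=C(C)/C=C/C2=C(C)[C@H](O[Si](C)(C)C(C)(C)C)[C@@H](O[Si](C)(C)C(C)(C)C)CC2(C)C)C(C)(C)C[C@H](O[Si](C)(C)C(C)(C)C)[C@H]1O[Si](C)(C)C(C)(C)C | intermediate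
27 | all-E (3S,4S,3'S,4'S)-7,8-didehydro-β,β-carotene-3,4,3',4'-tetrol (CNP0343957.1) | CC1=C(C#C/C(C)=C/C=C/C(C)=C/C=C/C=C(C)/C=C/C=C(C)/C=C/C2=C(C)[C@H](O)[C@@H](O)CC2(C)C)C(C)(C)C[C@H](O)[C@H]1O | target

**Step count**

Total: 18 steps. Longest linear sequence: 13 steps (steps 1–7, 12, 14, 15, 16, 17, 18; the branch through steps 8–11 is equally long).

**Steps most likely to fail**

Step 3. The catalyst may discriminate the two faces of this cyclic diene only moderately, so that the (3R,4R) series accompanies the wanted one after hydrolysis. The fallback sets out from diol 6 of insufficient enantiomeric purity and returns to the route at 6. Lipase-catalysed acylation (Burkholderia cepacia lipase, vinyl acetate, t-BuOMe, 30 °C) is expected, by analogy with trans-cyclohexane-1,2-diol and 3-hydroxy end groups of the ionone type, to acetylate the (3R,4R) antipode at the less hindered C3 hydroxyl. This would give [(3R,4R)-4-acetoxy-3-hydroxy-2,6,6-trimethylcyclohex-1-en-1-yl]methyl 2,2-dimethylpropanoate (the C3 acetate in carotenoid numbering) F1, which is removed by chromatography. The unreacted (3S,4S)-diol is carried on as 6 into step 5.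

Step 4. The protonated vinyl oxirane may open through a free allyl cation, letting water add syn (cis-diol), at C3 (which leads to the antipode), or triggering a hydride shift to a ketone. The fallback sets out from epoxide 5 and returns at diol 6. Buffered acetolysis (AcOH, NaOAc, rt) lets the carboxylate open C4 with inversion inside an ion pair, giving the (3S,4S)-4-acetoxy-3-hydroxy pivalate F2. Methanolysis of the acetate (K2CO3, MeOH, 0 °C), which is far faster than that of the pivalate, then releases 6.

Step 17. Thermal equilibration may leave 11Z material or begin to scramble the unhindered 9E bond of the acetylenic half, giving geometric mixtures that are hard to separate. The fallback sets out from bromide 23 (generated from 22 as in step 16) and returns at 26. Michaelis–Becker reaction with NaP(O)(OEt)2 (THF, 0 °C) gives the diethyl (2E)-5-[(3S,4S)-3,4-bis(TBS-oxy)-2,6,6-trimethylcyclohex-1-en-1-yl]-3-methylpent-2-en-4-yn-1-ylphosphonate F3. Its anion (KN(SiMe3)2, THF, −78 to 0 °C) undergoes Horner–Wadsworth–Emmons olefination with aldehyde 17, which is E-selective at C11=C12, to give 26 without a thermal isomerisation.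

**Further compounds**

F1 | step 3 | [(3R,4R)-4-acetoxy-3-hydroxy-2,6,6-trimethylcyclohex-1-en-1-yl]methyl 2,2-dimethylpropanoate (acetate on carotenoid C3 of the antipode) | CC1=C(COC(=O)C(C)(C)C)C(C)(C)C[C@@H](OC(C)=O)[C@@H]1O
F2 | step 4 | [(3S,4S)-3-acetoxy-4-hydroxy-2,6,6-trimethylcyclohex-1-en-1-yl]methyl 2,2-dimethylpropanoate (acetate on carotenoid C4) | CC1=C(COC(=O)C(C)(C)C)C(C)(C)C[C@H](O)[C@H]1OC(C)=O
F3 | step 17 | diethyl {(2E)-5-[(3S,4S)-3,4-bis(TBS-oxy)-2,6,6-trimethylcyclohex-1-en-1-yl]-3-methylpent-2-en-4-yn-1-yl}phosphonate | CC1=C(C#C/C(C)=C/CP(=O)(OCC)OCC)C(C)(C)C[C@H](O[Si](C)(C)C(C)(C)C)[C@H]1O[Si](C)(C)C(C)(C)C
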